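**Retrosynthetic overview**

1. Target 16 ⇐ epoxide 15: one hydrogenolysis removes seven benzyl groups and opens the oxirane at benzylic C4; the C3–O bond stays.
2. 15 ⇐ salicylaldehyde 11 + chiral styrylsulfonium salt 6: one-pot epoxy-annulation (O1–C2 oxa-Michael, C3–C4 ylide addition, C3–O closure) sets C2 and C3.
3. 11 ⇐ phloroglucinaldehyde 8 + acid 7: 4-O-galloylation fixes the future 7-O-ester, then mono-O-benzylation.
4. 6 ⇐ styrene 2 (from aldehyde 1) + sulfoxide 4 (from isothiocineole 3).
5. Ring order: A, B and galloyl rings are bought; the pyran C ring and a temporary 3,4-oxirane form together in step 6; the oxirane is opened in step 7.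

Assumption: 1, 3, 7 and 8 are taken as commercial, and the enantiomer of the isothiocineole auxiliary in step 6 is taken to be the one that gives the configuration drawn for 15 (both enantiomers of 3 are available from limonene).

**Route**

Step 1
Reactants: 1 3,4,5-tris(benzyloxy)benzaldehyde
Product: 2 3,4,5-tris(benzyloxy)styrene
Conditions: Ph3PCH3Br, KOtBu, THF, 0 °C → rt
Reagents that add atoms: methyltriphenylphosphonium bromide, C[P+](c1ccccc1)(c1ccccc1)c1ccccc1.[Br-]
Why: Wittig methylenation of a non-enolisable aryl aldehyde; no stereocenter is formed.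

Step 2
Reactants: 3 isothiocineole
Product: 4 isothiocineole S-oxide (oxygen exo, syn to the one-carbon bridge)
Conditions: NaIO4, MeOH/H2O, 0 °C → rt
Reagents that add atoms: sodium periodate, [Na+].[O-]I(=O)(=O)=O
Why: Periodate oxidation of a sulfide stops at the sulfoxide, oxygen goes to the exposed exo lone pair, and no carbon stereocenter is touched.

Step 3
Reactants: 4 isothiocineole S-oxide; 2 3,4,5-tris(benzyloxy)styrene
Product: 6 4,7,7-trimethyl-6-{(E)-2-[3,4,5-tris(benzyloxy)phenyl]ethenyl}-6-thiabicyclo[3.2.1]octan-6-ium triflate, via S-triflyloxysulfonium triflate 5 (not isolated)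
Conditions: Tf2O, CH2Cl2, −78 °C; then 2, −78 → −30 °C; then 2,6-lutidine; precipitate with Et2O
Reagents that add atoms: triflic anhydride, O=S(=O)(OS(=O)(=O)C(F)(F)F)C(F)(F)F
Why: Interrupted Pummerer-type alkenylation (known for diaryl and cyclic dialkyl sulfoxides with styrenes), in which the terminal styrene carbon attacks sulfur of the S–O-triflated sulfoxide and the benzylic cation loses a proton to give the (E)-alkenylsulfonium salt; the only α-hydrogen is at a bridgehead, so the normal Pummerer path is closed, and after triflate exchange at sulfur the alkene enters from the exposed exo side.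

Step 4
Reactants: 7 3,4,5-tris(benzyloxy)benzoic acid; 8 2,4,6-trihydroxybenzaldehyde
Product: 10 4-formyl-3,5-dihydroxyphenyl 3,4,5-tris(benzyloxy)benzoate, via 3,4,5-tris(benzyloxy)benzoyl chloride 9 (not isolated)
Conditions: (COCl)2, cat. DMF, CH2Cl2, 0 °C → rt, evaporate; then 8, Et3N (1.0 equiv), THF, −40 → 0 °C
Reagents that add atoms: none
Why: Regioselective O-acylation with an acid chloride, because the 4-OH para to the formyl group is the most acidic and the only non-chelated phenol, so one equivalent of base and acid chloride esterifies it and so fixes the later 7-O-gallate.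

Step 5
Reactants: 10 4-formyl-3,5-dihydroxyphenyl 3,4,5-tris(benzyloxy)benzoate
Product: 11 3-(benzyloxy)-4-formyl-5-hydroxyphenyl 3,4,5-tris(benzyloxy)benzoate
Conditions: BnOH, PPh3, DIAD, THF, 0 °C → rt
Reagents that add atoms: benzyl alcohol, OCc1ccccc1
Why: Mitsunobu etherification benzylates one of the two equivalent ortho-phenols under neutral conditions that spare the activated aryl ester, after which the remaining OH is locked in the formyl chelate and does not react.

Step 6
Reactants: 11 3-(benzyloxy)-4-formyl-5-hydroxyphenyl 3,4,5-tris(benzyloxy)benzoate; 6 isothiocineole-derived (E)-styrylsulfonium triflate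
Product: 15 (1aR,2R,7bR)-7-(benzyloxy)-2-[3,4,5-tris(benzyloxy)phenyl]-1a,7b-dihydro-2H-oxireno[2,3-c]chromen-5-yl 3,4,5-tris(benzyloxy)benzoate, via sodium phenoxide 12 (not isolated), via sulfonium ylide 13 (not isolated), via betaine 14 (not isolated)
Conditions: NaH (1.0 equiv), THF, 0 °C; then 6 (1.2 equiv, the enantiomer that delivers 15), CH2Cl2, −40 → 0 °C; filter through basic alumina
Reagents that add atoms: none
Why: Proposed new method: the phenoxide adds reversibly (oxa-Michael) to the β-carbon of the styrylsulfonium salt, the resulting ylide attacks the neighbouring formyl group through a six-membered transition state, and the trans-diaxial betaine closes to the oxirane with loss of the sulfide (intramolecular Corey–Chaykovsky epoxidation), so the pyran ring and the oxirane form in one operation; the 2-aryl group is expected to sit anti to the bulky sulfonium on C3 during C–C bond formation and oxygen then displaces sulfur with inversion, which would place the oxirane oxygen cis to the aryl group (2,3-cis), while the isothiocineole framework shields one ylide face and is meant to fix the absolute configuration by Curtin–Hammett selection over the reversible oxa-Michael step; the closest known reaction type is the epoxy-annulation of amino- and hydroxy-carbonyl compounds with vinylsulfonium salts (the sulfur counterpart of the Schweizer chromene synthesis) combined with chiral sulfonium-ylide epoxidation.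

Step 7
Reactants: 15 cis-3,4-epoxyflavan heptabenzyl ether
Product: 16 (−)-epigallocatechin 7-O-gallate, (2R,3R)-3,5-dihydroxy-2-(3,4,5-trihydroxyphenyl)chroman-7-yl 3,4,5-trihydroxybenzoate
Conditions: H2 (1 atm), 20% Pd(OH)2/C, THF/EtOAc (neutral), rt; filter under Ar, lyophilise
Reagents that add atoms: none
Why: Pd-catalysed hydrogenolysis cleaves the seven O-benzyl groups and the benzylic C4–O bond of the aryl oxirane (giving the homobenzylic alcohol) while the C3–O bond, the C2–O1 ring bond and the aryl ester are kept as in benzylated catechin gallates, so C2 and C3 are carried over unchanged and the neutral aprotic solvent avoids acid-induced Meinwald rearrangement.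

**Compound list**

1 | 3,4,5-tris(benzyloxy)benzaldehyde | O=Cc1cc(OCc2ccccc2)c(OCc2ccccc2)c(OCc2ccccc2)c1 | starting material
2 | 3,4,5-tris(benzyloxy)styrene | C=Cc1cc(OCc2ccccc2)c(OCc2ccccc2)c(OCc2ccccc2)c1 | intermediate
3 | 4,7,7-trimethyl-6-thiabicyclo[3.2.1]octane (isothiocineole, one enantiomer; the SMILES of 3–6, 13 and 14 omit the stereocenters of this auxiliary) | CC1CCC2CC1SC2(C)C | starting material
4 | isothiocineole 6-oxide, oxygen exo | CC1CCC2CC1S(=O)C2(C)C | intermediate
5 | 4,7,7-trimethyl-6-[(trifluoromethylsulfonyl)oxy]-6-thiabicyclo[3.2.1]octan-6-ium triflate (sulfur configuration labile, not assigned) | CC1CCC2CC1[S+](OS(=O)(=O)C(F)(F)F)C2(C)C.[O-]S(=O)(=O)C(F)(F)F | intermediate (not isolated)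
6 | 4,7,7-trimethyl-6-{(E)-2-[3,4,5-tris(benzyloxy)phenyl]ethenyl}-6-thiabicyclo[3.2.1]octan-6-ium triflate, alkenyl exo | CC1CCC2CC1[S+](/C=C/c3cc(OCc4ccccc4)c(OCc4ccccc4)c(OCc4ccccc4)c3)C2(C)C.[O-]S(=O)(=O)C(F)(F)F | intermediate
7 | 3,4,5-tris(benzyloxy)benzoic acid | OC(=O)c1cc(OCc2ccccc2)c(OCc2ccccc2)c(OCc2ccccc2)c1 | starting material
8 | 2,4,6-trihydroxybenzaldehyde | O=Cc1c(O)cc(O)cc1O | starting material
9 | 3,4,5-tris(benzyloxy)benzoyl chloride | ClC(=O)c1cc(OCc2ccccc2)c(OCc2ccccc2)c(OCc2ccccc2)c1 | intermediate (not isolated)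
10 | 4-formyl-3,5-dihydroxyphenyl 3,4,5-tris(benzyloxy)benzoate | O=Cc1c(O)cc(OC(=O)c2cc(OCc3ccccc3)c(OCc3ccccc3)c(OCc3ccccc3)c2)cc1O | intermediate
11 | 3-(benzyloxy)-4-formyl-5-hydroxyphenyl 3,4,5-tris(benzyloxy)benzoate | O=Cc1c(O)cc(OC(=O)c2cc(OCc3ccccc3)c(OCc3ccccc3)c(OCc3ccccc3)c2)cc1OCc1ccccc1 | intermediate
12 | sodium 3-(benzyloxy)-2-formyl-5-{[3,4,5-tris(benzyloxy)benzoyl]oxy}phenoxide | [Na+].[O-]c1cc(OC(=O)c2cc(OCc3ccccc3)c(OCc3ccccc3)c(OCc3ccccc3)c2)cc(OCc2ccccc2)c1C=O | intermediate (not isolated)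
13 | sulfonium ylide from oxa-Michael addition of 12 to 6, (R) at the ArO–CH(Ar) carbon | CC1CCC2CC1[S+]([CH-][C@H](Oc3cc(OC(=O)c4cc(OCc5ccccc5)c(OCc5ccccc5)c(OCc5ccccc5)c4)cc(OCc5ccccc5)c3C=O)c6cc(OCc7ccccc7)c(OCc7ccccc7)c(OCc7ccccc7)c6)C2(C)C | intermediate (not isolated)
14 | betaine, (2R,3S,4R)-3-sulfonio-4-oxidochroman (2-aryl trans to sulfonium, sulfonium trans to oxide) | CC1CCC2CC1[S+]([C@@H]3[C@@H](c6cc(OCc7ccccc7)c(OCc7ccccc7)c(OCc7ccccc7)c6)Oc4cc(OC(=O)c8cc(OCc5ccccc5)c(OCc5ccccc5)c(OCc5ccccc5)c8)cc(OCc5ccccc5)c4[C@H]3[O-])C2(C)C | intermediate (not isolated)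
15 | (1aR,2R,7bR)-7-(benzyloxy)-2-[3,4,5-tris(benzyloxy)phenyl]-1a,7b-dihydro-2H-oxireno[2,3-c]chromen-5-yl 3,4,5-tris(benzyloxy)benzoate (flavan numbering 2R,3R,4R; oxirane oxygen cis to the 2-aryl group) | O=C(Oc1cc(OCc3ccccc3)c2c(c1)O[C@H](c4cc(OCc5ccccc5)c(OCc5ccccc5)c(OCc5ccccc5)c4)[C@@H]6O[C@@H]62)c7cc(OCc8ccccc8)c(OCc8ccccc8)c(OCc8ccccc8)c7 | intermediate
16 | (−)-epigallocatechin 7-O-gallate | O=C(Oc1cc(O)c2c(c1)O[C@H](c1cc(O)c(O)c(O)c1)[C@H](O)C2)c1cc(O)c(O)c(O)c1 | target

**Step count and risks**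

Total steps: 7. Longest linear sequence: 4 (steps 4, 5, 6, 7 from 8; equally steps 1, 3, 6, 7 from 1).

Steps most likely to fail:

Step 6. The constitution of the annulation is well founded, but the cis/trans outcome and the ee rest on a model, and the ylide may decompose by α′,β-elimination or the activated ester may transfer its acyl group. The fallback sets out from 15 as obtained, whatever its stereoisomer composition, and moves stereocontrol to a later catalytic step. A Lewis acid (ZnBr2 or cat. Bi(OTf)3, CH2Cl2) opens the oxirane at C4 and a 1,2-hydride shift (Meinwald rearrangement) gives the configurationally labile 5-(benzyloxy)-3-oxo-2-[3,4,5-tris(benzyloxy)phenyl]chroman-7-yl 3,4,5-tris(benzyloxy)benzoate F3. Noyori transfer hydrogenation with dynamic kinetic resolution (RuCl(p-cymene)(TsDPEN), HCO2H/Et3N, catalyst enantiomer chosen to give 3R) reduces the rapidly racemising ketone anti to the 2-aryl group to the cis alcohol (2R,3R)-5-(benzyloxy)-3-hydroxy-2-[3,4,5-tris(benzyloxy)phenyl]chroman-7-yl 3,4,5-tris(benzyloxy)benzoate F4. F4 is debenzylated under the conditions of step 7 and comes back to the route at 16.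

Step 3. The S–O-triflated sulfoxide carries a tertiary C–S bond and may fragment, and the electron-rich styrene may oligomerise. The fallback sets out from 2 and gives up the auxiliary. Diphenyl sulfoxide/Tf2O and 2 give the known type of reagent diphenyl{(E)-2-[3,4,5-tris(benzyloxy)phenyl]ethenyl}sulfonium triflate F1, which has no β-hydrogens. With 12 under the conditions of step 6, F1 gives the epoxide as a racemic stereoisomer mixture, 7-(benzyloxy)-2-[3,4,5-tris(benzyloxy)phenyl]-1a,7b-dihydro-2H-oxireno[2,3-c]chromen-5-yl 3,4,5-tris(benzyloxy)benzoate F2. F2 is then taken through the rearrangement and dynamic kinetic resolution described for step 6 and comes back to the route at 16.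

Step 4. Mono-acylation of one of three phenols may give mixtures, and the product is an activated aryl ester. The fallback sets out from 8 and postpones the ester until only one free, non-chelated phenol is left. TBSCl/imidazole silylates the 4-OH to give 4-[(tert-butyldimethylsilyl)oxy]-2,6-dihydroxybenzaldehyde F5. Mitsunobu benzylation as in step 5 gives 2-(benzyloxy)-4-[(tert-butyldimethylsilyl)oxy]-6-hydroxybenzaldehyde F6. TBAF/AcOH gives 2-(benzyloxy)-4,6-dihydroxybenzaldehyde F7, whose only non-chelated phenol is acylated with 9 and Et3N; this comes back to the route at 11.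

**Further compounds**

F1 | step 3 | diphenyl{(E)-2-[3,4,5-tris(benzyloxy)phenyl]ethenyl}sulfonium triflate | c1ccc(cc1)[S+](/C=C/c1cc(OCc2ccccc2)c(OCc2ccccc2)c(OCc2ccccc2)c1)c1ccccc1.[O-]S(=O)(=O)C(F)(F)F
F2 | step 3 | 7-(benzyloxy)-2-[3,4,5-tris(benzyloxy)phenyl]-1a,7b-dihydro-2H-oxireno[2,3-c]chromen-5-yl 3,4,5-tris(benzyloxy)benzoate, racemic stereoisomer mixture (no stereocenter defined) | O=C(Oc1cc(OCc3ccccc3)c2c(c1)OC(c4cc(OCc5ccccc5)c(OCc5ccccc5)c(OCc5ccccc5)c4)C6OC62)c7cc(OCc8ccccc8)c(OCc8ccccc8)c(OCc8ccccc8)c7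
F3 | step 6 | 5-(benzyloxy)-3-oxo-2-[3,4,5-tris(benzyloxy)phenyl]chroman-7-yl 3,4,5-tris(benzyloxy)benzoate (C2 labile, racemic) | O=C(Oc1cc(OCc3ccccc3)c2c(c1)OC(c4cc(OCc5ccccc5)c(OCc5ccccc5)c(OCc5ccccc5)c4)C(=O)C2)c7cc(OCc8ccccc8)c(OCc8ccccc8)c(OCc8ccccc8)c7
F4 | step 6 | (2R,3R)-5-(benzyloxy)-3-hydroxy-2-[3,4,5-tris(benzyloxy)phenyl]chroman-7-yl 3,4,5-tris(benzyloxy)benzoate | O=C(Oc1cc(OCc3ccccc3)c2c(c1)O[C@H](c4cc(OCc5ccccc5)c(OCc5ccccc5)c(OCc5ccccc5)c4)[C@H](O)C2)c7cc(OCc8ccccc8)c(OCc8ccccc8)c(OCc8ccccc8)c7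
F5 | step 4 | 4-[(tert-butyldimethylsilyl)oxy]-2,6-dihydroxybenzaldehyde | O=Cc1c(O)cc(O[Si](C)(C)C(C)(C)C)cc1O
F6 | step 4 | 2-(benzyloxy)-4-[(tert-butyldimethylsilyl)oxy]-6-hydroxybenzaldehyde | O=Cc1c(O)cc(O[Si](C)(C)C(C)(C)C)cc1OCc1ccccc1
F7 | step 4 | 2-(benzyloxy)-4,6-dihydroxybenzaldehyde | O=Cc1c(O)cc(O)cc1OCc1ccccc1
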